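**Retrosynthetic overview**

1. Numbering (germacrane): C1 ketone, C2/C3 methylenes, C4/C5 epoxide carbons, C6 lactone carbinol, C7=C11 butenolide alkene, C8 methacrylate carbinol, C9 methylene, C10 acetoxy carbon, C12 lactone carbonyl, C13 acetoxymethyl. The strategy rests on one feature: in the ten-membered ring (C1–C10) the C1 carbonyl faces C6, the acidic γ-carbon of the 7(11)-en-12,6-olide, and the C4–C5 epoxide is cis. The ring is therefore the vinylogous retro-aldol product of a decalin that has an extra C1–C6 bond and an ordinary C4=C5 cyclohexene as ring A (C1–C6).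
2. Disconnections: epoxide ⇒ (4Z)-alkene; ten-membered ring ⇒ tricyclic C1 carbinol by C1–C6 cleavage; tricycle ⇒ intramolecular Diels–Alder reaction (C2–C3 and C1–C6) of a γ-(2-methylallylidene)butenolide with a C1=C2 silyl enol ether; C5–C6 ⇒ vinylogous aldol with methacrolein; C1–C2 ⇒ MeMgBr on a Weinreb amide; C7–C8 ⇒ Fukuyama coupling of a 4-furylzinc (from 3-furanmethanol) with an (R)-citramalate thioester.
3. Ring order: furan (bought) → butenolide (furan oxidation) → rings A and B together (Diels–Alder) → ten-membered ring by cutting the bond shared by rings A and B → epoxide last. C10 comes from (R)-citramalic acid, C8 from a catalyst-controlled ketone reduction, C6 from the quench of the key step, C4/C5 from the last epoxidation.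

Key step: step 19

**Remarks on the chemistry (assumptions)**

- O8 is carried as a triisopropylsilyl ether, so that it survives the acidic removal of the two tertiary triethylsilyl ethers and the primary tert-butyldimethylsilyl ether before the key step.
- Silyl triflate and amine enolise the methyl ketone as well as the butenolide; the vinylogous aldol is therefore run on the fully silylated compound and the spectator enol silane is hydrolysed in the work-up.
- The configuration at C1 and C6 of the cycloadduct is erased in step 19; one isomer (cis-fused) is drawn.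

**Route**

Step 1
Reactants: 1 3-furanmethanol
Product: 2 tert-butyl(furan-3-ylmethoxy)dimethylsilane
Conditions: TBSCl, imidazole, DMF, 0 °C to rt
Reagents that add atoms: tert-butyldimethylsilyl chloride, CC(C)(C)[Si](C)(C)Cl
Why: Standard silylation of a primary alcohol, which installs the silyl group that is moved to carbon in the next step.

Step 2
Reactants: 2 tert-butyl(furan-3-ylmethoxy)dimethylsilane
Product: 4 [2-(tert-butyldimethylsilyl)furan-3-yl]methanol, via 2-lithiofuran 3 (not isolated)
Conditions: n-BuLi, HMPA, THF, −78 to −20 °C; aq NH4Cl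
Reagents that add atoms: none
Why: The oxygenated side chain directs lithiation to the neighbouring furan α-carbon and the carbanion then takes the silyl group from oxygen (1,4 O→C silyl shift, retro-Brook type), which marks the future C12.

Step 3
Reactants: 4 [2-(tert-butyldimethylsilyl)furan-3-yl]methanol
Product: 6 [2-(tert-butyldimethylsilyl)-4-iodofuran-3-yl]methanol, via dilithio species 5 (not isolated)
Conditions: n-BuLi (2.2 equiv), DME, 0 °C; I2, −78 °C to rt; aq NH4Cl
Reagents that add atoms: iodine, II
Why: With the adjacent α-position blocked by silicon, the lithium alkoxide should direct the second lithiation to the neighbouring β-carbon (future C7) and not to the remote α-CH (directed ortho-lithiation), and iodine traps the carbanion.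

Step 4
Reactants: 6 [2-(tert-butyldimethylsilyl)-4-iodofuran-3-yl]methanol
Product: 7 tert-butyl{[2-(tert-butyldimethylsilyl)-4-iodofuran-3-yl]methoxy}dimethylsilane
Conditions: TBSCl, imidazole, DMF, rt
Reagents that add atoms: tert-butyldimethylsilyl chloride, CC(C)(C)[Si](C)(C)Cl
Why: Standard silylation that protects O13 before the organometallic steps.

Step 5
Reactants: 8 (R)-citramalic acid
Product: 9 2-[(4R)-2,2,4-trimethyl-5-oxo-1,3-dioxolan-4-yl]acetic acid
Conditions: Me2C(OMe)2, TsOH (cat.), rt
Reagents that add atoms: 2,2-dimethoxypropane, COC(C)(C)OC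
Why: Acetalisation selects the five-membered dioxolanone across the α-hydroxy acid, which protects O10 and activates C1 while leaving the C8 carboxyl free and the quaternary centre untouched.

Step 6
Reactants: 9 2-[(4R)-2,2,4-trimethyl-5-oxo-1,3-dioxolan-4-yl]acetic acid
Product: 10 S-ethyl 2-[(4R)-2,2,4-trimethyl-5-oxo-1,3-dioxolan-4-yl]ethanethioate
Conditions: EtSH, DCC, DMAP (cat.), CH2Cl2, 0 °C to rt
Reagents that add atoms: ethanethiol, CCS
Why: Steglich-type thioesterification of the only free carboxyl group gives the acyl donor for the ketone synthesis.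

Step 7
Reactants: 7 tert-butyl{[2-(tert-butyldimethylsilyl)-4-iodofuran-3-yl]methoxy}dimethylsilane; 10 S-ethyl 2-[(4R)-2,2,4-trimethyl-5-oxo-1,3-dioxolan-4-yl]ethanethioate
Product: 13 (5R)-5-{2-[5-(tert-butyldimethylsilyl)-4-(tert-butyldimethylsilyloxymethyl)furan-3-yl]-2-oxoethyl}-2,2,5-trimethyl-1,3-dioxolan-4-one, via 4-furyllithium 11 (not isolated), via 4-furylzinc chloride 12 (not isolated)
Conditions: 7, t-BuLi (2.0 equiv), Et2O, −78 °C; ZnCl2, THF, −78 to 0 °C; then 10, PdCl2(PPh3)2 (5 mol%), THF/toluene, rt
Reagents that add atoms: none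
Why: Iodine–lithium exchange and transmetalation give an arylzinc that leaves the dioxolanone alone, and the Fukuyama coupling with the thioester stops at the ketone and forms C7–C8.

Step 8
Reactants: 13 furyl ketone
Product: 14 (5R)-5-{(2S)-2-[5-(tert-butyldimethylsilyl)-4-(tert-butyldimethylsilyloxymethyl)furan-3-yl]-2-hydroxyethyl}-2,2,5-trimethyl-1,3-dioxolan-4-one
Conditions: RuCl(p-cymene)[(S,S)-TsDPEN] (2 mol%), HCO2H/Et3N (5:2), CH2Cl2, rt
Reagents that add atoms: none
Why: Noyori asymmetric transfer hydrogenation, in which the furyl ring takes the aryl position of the organised transition state, so the (S,S) catalyst should deliver hydride to the face that gives (8S), independent of the remote C10 centre.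

Step 9
Reactants: 14 (8S) furyl carbinol
Product: 15 O8-triisopropylsilyl ether of 14
Conditions: TIPSOTf, 2,6-lutidine, CH2Cl2, −78 to 0 °C (on the crude alcohol)
Reagents that add atoms: triisopropylsilyl triflate, CC(C)[Si](C(C)C)(C(C)C)OS(=O)(=O)C(F)(F)F
Why: Immediate silylation of the hindered secondary alcohol forestalls its translactonisation onto the dioxolanone and installs the one silyl group that must outlast all the others.

Step 10
Reactants: 15 O8-triisopropylsilyl dioxolanone
Product: 16 (2R,4S)-4-[5-(tert-butyldimethylsilyl)-4-(tert-butyldimethylsilyloxymethyl)furan-3-yl]-2-hydroxy-N-methoxy-N,2-dimethyl-4-(triisopropylsilyloxy)butanamide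
Conditions: MeNHOMe·HCl, i-PrMgCl, THF, −20 to 0 °C
Reagents that add atoms: N,O-dimethylhydroxylamine hydrochloride, CNOC.Cl
Why: The magnesium amide opens the activated dioxolanone at C1 and the hemiketal alkoxide loses acetone, which gives the Weinreb amide with a free tertiary O10–H.

Step 11
Reactants: 16 Weinreb amide
Product: 17 (3R,5S)-5-[5-(tert-butyldimethylsilyl)-4-(tert-butyldimethylsilyloxymethyl)furan-3-yl]-3-hydroxy-3-methyl-5-(triisopropylsilyloxy)pentan-2-one
Conditions: MeMgBr (3.5 equiv), THF, 0 °C; aq NH4Cl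
Reagents that add atoms: methylmagnesium bromide, C[Mg]Br
Why: Weinreb ketone synthesis, in which the chelated tetrahedral intermediate prevents over-addition, brings in C2 as the methyl ketone.

Step 12
Reactants: 17 furan methyl ketone
Product: 18 3-(tert-butyldimethylsilyloxymethyl)-4-[(1S,3R)-3-hydroxy-3-methyl-4-oxo-1-(triisopropylsilyloxy)pentyl]furan-2(5H)-one
Conditions: AcOOH (1.5 equiv, in AcOH), NaOAc, CH2Cl2, 0 °C to rt
Reagents that add atoms: peracetic acid, CC(=O)OO
Why: Peracid oxidation of a 2-silylfuran (ipso attack at the silyl-bearing carbon, carbon-to-oxygen silyl shift, protodesilylation) should place the carbonyl at C12 and the CH2 at C6, and the buffered peracid is consumed by the electron-rich furan well before Baeyer–Villiger oxidation of the ketone can compete.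

Step 13
Reactants: 18 butenolide
Product: 19 tris(triethylsilyl) derivative of 18 (2-triethylsilyloxyfuran, O10 triethylsilyl ether, C1=C2 triethylsilyl enol ether)
Conditions: TESOTf (3.5 equiv), Et3N (5 equiv), CH2Cl2, −78 to 0 °C; pentane, filtration; used crude
Reagents that add atoms: triethylsilyl triflate, CC[Si](CC)(CC)OS(=O)(=O)C(F)(F)F
Why: Soft enolisation silylates the tertiary alcohol, aromatises the butenolide to the 2-silyloxyfuran and unavoidably enolises the methyl ketone as well (toward C2 only, since C10 is quaternary), so all three sites are deliberately driven to completion to give one defined compound.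

Step 14
Reactants: 19 tris(triethylsilyl) compound; 20 methacrolein
Product: 22 5-(1-hydroxy-2-methylprop-2-enyl)butenolide with the methyl ketone restored and O10 triethylsilyl ether (mixture of C5/C6 isomers), via enol silane aldol adduct 21 (not isolated)
Conditions: 20 (1.05 equiv), BF3·OEt2 (1.1 equiv), CH2Cl2, −78 °C; aq NaHCO3; then 1 M HCl, THF, 0 °C
Reagents that add atoms: methacrolein (20), C=C(C)C=O
Why: Vinylogous Mukaiyama aldol, in which the aromatic 2-silyloxyfuran is expected to be the much stronger π-nucleophile of the two enol silanes and attacks the activated aldehyde through C6 to form C5–C6, after which brief acid returns the spectator enol silane to the ketone; the new C5 and C6 centres are inconsequential because both carbons become sp2 in step 15.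

Step 15
Reactants: 22 aldol adduct
Product: 24 3-(tert-butyldimethylsilyloxymethyl)-5-[(Z)-2-methylprop-2-enylidene]-4-[(1S,3R)-3-methyl-4-oxo-3-(triethylsilyloxy)-1-(triisopropylsilyloxy)pentyl]furan-2(5H)-one, via C5 mesylate 23 (not isolated)
Conditions: MsCl, Et3N, CH2Cl2, 0 °C; then DBU, rt
Reagents that add atoms: none
Why: Mesylation and E1cB elimination through the furanolate should give the Z ylidene (C4 syn to the ring oxygen), because the E isomer would press the isopropenyl group against the C8 substituent on C7.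

Step 16
Reactants: 24 (Z)-ylidene butenolide methyl ketone
Product: 25 C1=C2 triethylsilyl enol ether of 24 (triene)
Conditions: TESOTf (1.5 equiv), Et3N (3 equiv), CH2Cl2, −78 to 0 °C
Reagents that add atoms: triethylsilyl triflate, CC[Si](CC)(CC)OS(=O)(=O)C(F)(F)F
Why: Soft enolisation is regiospecific because only C2 carries α-hydrogens and the ylidene butenolide no longer has a γ-hydrogen.

Step 17
Reactants: 25 triene
Product: 26 tricyclic cycloadduct (rings A and B fused at C1–C6, butenolide fused at C6–C7; O1 and O10 triethylsilyl, O13 tert-butyldimethylsilyl, O8 triisopropylsilyl; drawn cis-fused)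
Conditions: degassed toluene (0.005 M), BHT, Et3N (1%), 150 °C, sealed tube
Reagents that add atoms: none
Why: Intramolecular inverse-electron-demand Diels–Alder reaction in which the electron-rich enol silane (nucleophilic C2) adds to the electron-poor dienyl lactone C3=C4–C5=C6 (C3 is the remote acceptor terminus of the trienoate), the four-atom tether C7–C8–C9–C10 forcing C2–C3 and C1–C6 to form and rings A and B to close together; facial and endo/exo selectivity do not matter because C1 and C6 are erased in step 19.

Step 18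
Reactants: 26 tricyclic cycloadduct
Product: 27 tricyclic 1,10,13-triol with O8 triisopropylsilyl ether
Conditions: HF·pyridine, pyridine, THF, 0 °C to rt
Reagents that add atoms: none
Why: Acidic fluoride desilylation should remove the two tertiary triethylsilyl ethers and the primary tert-butyldimethylsilyl ether while the hindered secondary triisopropylsilyl ether survives, and the non-basic medium does not trigger the fragmentation early.

Step 19
Reactants: 27 tricyclic triol
Product: 30 (4Z,6S,8S,10R)-10,13-dihydroxy-1-oxo-8-(triisopropylsilyloxy)germacra-4,7(11)-dien-12,6-olide, via tripotassium trialkoxide 28 (not isolated), via tripotassium furanolate 29 (not isolated)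
Conditions: KN(SiMe3)2 (3.3 equiv), THF, −78 to −40 °C; then transfer into AcOH/THF at −78 °C
Reagents that add atoms: none
Why: Proposed new method: KN(SiMe3)2 converts 27 into its trialkoxide, and the C1 alkoxide, whose C1–C6 bond is held roughly at right angles to the lactone plane and so is aligned with the C7=C11–C12=O π system, releases C6 as a potassium 2-furanolate, which creates the C1 ketone (a vinylogous retro-aldol); the closest known reaction types are the retro-aldol ring expansion of bicyclic aldolates (De Mayo sequence) and the base-induced reversal of vinylogous aldol adducts of butenolides. No ring is closed end to end: the ten-membered carbocycle appears as the periphery of the two six-membered rings once their shared bond is cut, so no bond-forming transition state carries medium-ring entropy or transannular strain, and the 4Z alkene is inherited from the cyclohexene. The reaction should be driven by the exchange of a localised tertiary alkoxide for an aromatic, delocalised anion and by relief of three contiguous fully substituted carbons (C10, C1, C6), and every C1/C6 isomer of 27 gives the same anion 29. The only new stereocentre, C6, is set in the cold acetic acid quench: allylic strain between C8–H and the C13 methylene holds C9 and the ring loop over one face of the planar furanolate, so the proton should arrive on the open face and give (6S). The step needs bond selectivity, which is secured because of the three C–C bonds at C1 only C1–C6 can leave as a stabilised anion, while the O10 and O13 alkoxides have no such pathway and the O13 oxide cannot be eliminated. It also needs site selectivity in the quench (C6 rather than C4 or C11), which should follow from the twist of the Z alkene out of the furan plane, keeping charge off C4, and from the return to the conjugated butenolide.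

Step 20
Reactants: 30 ten-membered ketone diol
Product: 31 (4Z,6S,8S,10R)-10,13-diacetoxy-1-oxo-8-(triisopropylsilyloxy)germacra-4,7(11)-dien-12,6-olide
Conditions: Ac2O, DMAP, pyridine, rt to 40 °C
Reagents that add atoms: acetic anhydride, CC(=O)OC(C)=O
Why: DMAP-catalysed acylation esterifies the primary O13–H at once and the tertiary α-ketol O10–H more slowly, and the weak amine base should not reach the C6–H.

Step 21
Reactants: 31 diacetate
Product: 32 (4Z,6S,8S,10R)-10,13-diacetoxy-8-hydroxy-1-oxogermacra-4,7(11)-dien-12,6-olide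
Conditions: HF·pyridine, THF, 0 °C to rt
Reagents that add atoms: none
Why: Fluoride under acidic conditions cleaves the silyl ether without acetyl migration and without base-induced loss of the allylic C13 acetate.

Step 22
Reactants: 32 C8 alcohol; 33 methacrylic anhydride
Product: 34 (4Z,6S,8S,10R)-10,13-diacetoxy-8-(methacryloyloxy)-1-oxogermacra-4,7(11)-dien-12,6-olide
Conditions: 33, DMAP, Et3N, BHT, CH2Cl2, 0 °C to rt
Reagents that add atoms: methacrylic anhydride (33), C=C(C)C(=O)OC(=O)C(C)=C
Why: DMAP-catalysed acylation of the secondary allylic alcohol should outrun acetyl migration from O10.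

Step 23
Reactants: 34 triester alkene
Product: 35 target, (4R,5S,6R,8S,10R)-10,13-diacetoxy-4,5-epoxy-8-(methacryloyloxy)-1-oxogermacr-7(11)-en-12,6-olide
Conditions: mCPBA, NaHCO3, CH2Cl2, 0 °C
Reagents that add atoms: 3-chloroperbenzoic acid, OOC(=O)c1cccc(Cl)c1
Why: Prilezhaev epoxidation of the only electron-rich alkene (the butenolide and methacrylate alkenes are deactivated); with C6–H eclipsing the Z alkene, the peracid should attack the peripheral face, which is the face of the C6–O bond and opposite to C7 and the ring interior, giving the cis (4R,5S) epoxide.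

**Compound list**

1 | 3-furanmethanol | OCc1ccoc1 | starting material
2 | tert-butyl(furan-3-ylmethoxy)dimethylsilane | CC(C)(C)[Si](C)(C)OCc1ccoc1 | intermediate
3 | [3-(tert-butyldimethylsilyloxymethyl)furan-2-yl]lithium | CC(C)(C)[Si](C)(C)OCc1ccoc1[Li] | intermediate
4 | [2-(tert-butyldimethylsilyl)furan-3-yl]methanol | CC(C)(C)[Si](C)(C)c1occc1CO | intermediate
5 | lithium [2-(tert-butyldimethylsilyl)-4-lithiofuran-3-yl]methoxide | CC(C)(C)[Si](C)(C)c1occ([Li])c1CO[Li] | intermediate
6 | [2-(tert-butyldimethylsilyl)-4-iodofuran-3-yl]methanol | CC(C)(C)[Si](C)(C)c1occ(I)c1CO | intermediate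
7 | tert-butyl{[2-(tert-butyldimethylsilyl)-4-iodofuran-3-yl]methoxy}dimethylsilane | CC(C)(C)[Si](C)(C)OCc1c(I)coc1[Si](C)(C)C(C)(C)C | intermediate
8 | (R)-citramalic acid | OC(=O)C[C@@](C)(O)C(=O)O | starting material
9 | 2-[(4R)-2,2,4-trimethyl-5-oxo-1,3-dioxolan-4-yl]acetic acid | OC(=O)C[C@@]1(C)OC(C)(C)OC1=O | intermediate
10 | S-ethyl 2-[(4R)-2,2,4-trimethyl-5-oxo-1,3-dioxolan-4-yl]ethanethioate | CCSC(=O)C[C@@]1(C)OC(C)(C)OC1=O | intermediate
11 | [5-(tert-butyldimethylsilyl)-4-(tert-butyldimethylsilyloxymethyl)furan-3-yl]lithium | CC(C)(C)[Si](C)(C)OCc1c([Li])coc1[Si](C)(C)C(C)(C)C | intermediate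
12 | [5-(tert-butyldimethylsilyl)-4-(tert-butyldimethylsilyloxymethyl)furan-3-yl]zinc chloride | CC(C)(C)[Si](C)(C)OCc1c([Zn]Cl)coc1[Si](C)(C)C(C)(C)C | intermediate
13 | (5R)-5-{2-[5-(tert-butyldimethylsilyl)-4-(tert-butyldimethylsilyloxymethyl)furan-3-yl]-2-oxoethyl}-2,2,5-trimethyl-1,3-dioxolan-4-one | CC(C)(C)[Si](C)(C)OCc1c(coc1[Si](C)(C)C(C)(C)C)C(=O)C[C@@]1(C)OC(C)(C)OC1=O | intermediate
14 | (5R)-5-{(2S)-2-[5-(tert-butyldimethylsilyl)-4-(tert-butyldimethylsilyloxymethyl)furan-3-yl]-2-hydroxyethyl}-2,2,5-trimethyl-1,3-dioxolan-4-one | O[C@H](c1coc([Si](C)(C)C(C)(C)C)c1CO[Si](C)(C)C(C)(C)C)C[C@@]1(C)OC(C)(C)OC1=O | intermediate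
15 | O8-triisopropylsilyl ether of 14 | CC(C)[Si](C(C)C)(C(C)C)O[C@H](c1coc([Si](C)(C)C(C)(C)C)c1CO[Si](C)(C)C(C)(C)C)C[C@@]1(C)OC(C)(C)OC1=O | intermediate
16 | (2R,4S)-4-[5-(tert-butyldimethylsilyl)-4-(tert-butyldimethylsilyloxymethyl)furan-3-yl]-2-hydroxy-N-methoxy-N,2-dimethyl-4-(triisopropylsilyloxy)butanamide | CC(C)[Si](C(C)C)(C(C)C)O[C@H](c1coc([Si](C)(C)C(C)(C)C)c1CO[Si](C)(C)C(C)(C)C)C[C@@](C)(O)C(=O)N(C)OC | intermediate
17 | (3R,5S)-5-[5-(tert-butyldimethylsilyl)-4-(tert-butyldimethylsilyloxymethyl)furan-3-yl]-3-hydroxy-3-methyl-5-(triisopropylsilyloxy)pentan-2-one | CC(C)[Si](C(C)C)(C(C)C)O[C@H](c1coc([Si](C)(C)C(C)(C)C)c1CO[Si](C)(C)C(C)(C)C)C[C@@](C)(O)C(C)=O | intermediate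
18 | 3-(tert-butyldimethylsilyloxymethyl)-4-[(1S,3R)-3-hydroxy-3-methyl-4-oxo-1-(triisopropylsilyloxy)pentyl]furan-2(5H)-one | CC(C)[Si](C(C)C)(C(C)C)O[C@H](C1=C(CO[Si](C)(C)C(C)(C)C)C(=O)OC1)C[C@@](C)(O)C(C)=O | intermediate
19 | tris(triethylsilyl) derivative of 18: 2-triethylsilyloxyfuran, O10 triethylsilyl ether, C1=C2 triethylsilyl enol ether | CC(C)[Si](C(C)C)(C(C)C)O[C@H](c1coc(O[Si](CC)(CC)CC)c1CO[Si](C)(C)C(C)(C)C)C[C@@](C)(O[Si](CC)(CC)CC)C(=C)O[Si](CC)(CC)CC | intermediate
20 | methacrolein | C=C(C)C=O | starting material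
21 | C5-hydroxy aldol adduct still carrying the C1=C2 enol silane (C5/C6 isomer mixture) | CC(C)[Si](C(C)C)(C(C)C)O[C@H](C1=C(CO[Si](C)(C)C(C)(C)C)C(=O)OC1C(O)C(C)=C)C[C@@](C)(O[Si](CC)(CC)CC)C(=C)O[Si](CC)(CC)CC | intermediate
22 | 3-(tert-butyldimethylsilyloxymethyl)-5-(1-hydroxy-2-methylprop-2-enyl)-4-[(1S,3R)-3-methyl-4-oxo-3-(triethylsilyloxy)-1-(triisopropylsilyloxy)pentyl]furan-2(5H)-one (C5/C6 isomer mixture) | CC(C)[Si](C(C)C)(C(C)C)O[C@H](C1=C(CO[Si](C)(C)C(C)(C)C)C(=O)OC1C(O)C(C)=C)C[C@@](C)(O[Si](CC)(CC)CC)C(C)=O | intermediate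
23 | C5 methanesulfonate of 22 | CC(C)[Si](C(C)C)(C(C)C)O[C@H](C1=C(CO[Si](C)(C)C(C)(C)C)C(=O)OC1C(OS(C)(=O)=O)C(C)=C)C[C@@](C)(O[Si](CC)(CC)CC)C(C)=O | intermediate
24 | 3-(tert-butyldimethylsilyloxymethyl)-5-[(Z)-2-methylprop-2-enylidene]-4-[(1S,3R)-3-methyl-4-oxo-3-(triethylsilyloxy)-1-(triisopropylsilyloxy)pentyl]furan-2(5H)-one | CC(C)[Si](C(C)C)(C(C)C)O[C@H](C1=C(CO[Si](C)(C)C(C)(C)C)C(=O)O/C1=C\C(C)=C)C[C@@](C)(O[Si](CC)(CC)CC)C(C)=O | intermediate
25 | C1=C2 triethylsilyl enol ether of 24 (triene) | CC(C)[Si](C(C)C)(C(C)C)O[C@H](C1=C(CO[Si](C)(C)C(C)(C)C)C(=O)O/C1=C\C(C)=C)C[C@@](C)(O[Si](CC)(CC)CC)C(=C)O[Si](CC)(CC)CC | intermediate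
26 | tricyclic cycloadduct: C1–C6-fused decalin (ring A C1–C6 with C4=C5, ring B C1, C6–C10) with the butenolide fused at C6–C7; O1 and O10 triethylsilyl, O13 tert-butyldimethylsilyl, O8 triisopropylsilyl; cis-fused isomer drawn | CC(C)[Si](C(C)C)(C(C)C)O[C@H]1C[C@@](C)(O[Si](CC)(CC)CC)[C@@]2(O[Si](CC)(CC)CC)CCC(C)=C[C@]23OC(=O)C(CO[Si](C)(C)C(C)(C)C)=C13 | intermediate
27 | tricyclic 1,10,13-triol with O8 triisopropylsilyl ether | CC(C)[Si](C(C)C)(C(C)C)O[C@H]1C[C@@](C)(O)[C@@]2(O)CCC(C)=C[C@]23OC(=O)C(CO)=C13 | intermediate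
28 | tripotassium trialkoxide of 27 | CC(C)[Si](C(C)C)(C(C)C)O[C@H]1C[C@@](C)(O[K])[C@@]2(O[K])CCC(C)=C[C@]23OC(=O)C(CO[K])=C13 | intermediate
29 | tripotassium salt of the ring-opened ten-membered 2-furanolate (C1 ketone, 4Z alkene, O10 and O13 alkoxides) | CC(C)[Si](C(C)C)(C(C)C)O[C@H]1C[C@@](C)(O[K])C(=O)CC/C(C)=C\c2oc(O[K])c(CO[K])c12 | intermediate
30 | (4Z,6S,8S,10R)-10,13-dihydroxy-1-oxo-8-(triisopropylsilyloxy)germacra-4,7(11)-dien-12,6-olide | CC(C)[Si](C(C)C)(C(C)C)O[C@H]1C[C@@](C)(O)C(=O)CC/C(C)=C\[C@@H]2OC(=O)C(CO)=C12 | intermediate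
31 | (4Z,6S,8S,10R)-10,13-diacetoxy-1-oxo-8-(triisopropylsilyloxy)germacra-4,7(11)-dien-12,6-olide | CC(C)[Si](C(C)C)(C(C)C)O[C@H]1C[C@@](C)(OC(C)=O)C(=O)CC/C(C)=C\[C@@H]2OC(=O)C(COC(C)=O)=C12 | intermediate
32 | (4Z,6S,8S,10R)-10,13-diacetoxy-8-hydroxy-1-oxogermacra-4,7(11)-dien-12,6-olide | O[C@H]1C[C@@](C)(OC(C)=O)C(=O)CC/C(C)=C\[C@@H]2OC(=O)C(COC(C)=O)=C12 | intermediate
33 | methacrylic anhydride | C=C(C)C(=O)OC(=O)C(C)=C | starting material
34 | (4Z,6S,8S,10R)-10,13-diacetoxy-8-(methacryloyloxy)-1-oxogermacra-4,7(11)-dien-12,6-olide | C=C(C)C(=O)O[C@H]1C[C@@](C)(OC(C)=O)C(=O)CC/C(C)=C\[C@@H]2OC(=O)C(COC(C)=O)=C12 | intermediate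
35 | CNP0172381.2, (4R,5S,6R,8S,10R)-10,13-diacetoxy-4,5-epoxy-8-(methacryloyloxy)-1-oxogermacr-7(11)-en-12,6-olide | C=C(C)C(=O)O[C@H]1C[C@@](C)(OC(C)=O)C(=O)CC[C@@]2(C)O[C@H]2[C@@H]2OC(=O)C(COC(C)=O)=C12 | target

**Step count and risks**

Total step count: 23. Longest linear sequence: 21 steps (steps 1–4 and 7–23, from 3-furanmethanol); the citramalate branch (steps 5–6) joins at step 7.

Steps most likely to fail:

1. Step 19 (key step). The alkoxide may not fragment cleanly. The delocalised anion may be protonated at C4 or C11 or from the wrong face, or it may re-close by transannular aldol during the quench. Fallback (known chemistry, conventional closure of the ten-membered ring at C5–C6), setting out from 17 and returning at 30: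
   - Propargyl alcohol is converted by copper-catalysed anti-carbomagnesiation (MeMgBr, CuI) and iodinolysis into (Z)-3-iodo-2-methylprop-2-en-1-ol F1, and by an Appel reaction (CBr4, PPh3) into (Z)-3-bromo-1-iodo-2-methylprop-1-ene F2.
   - The dianion of 17 (LiN(i-Pr)2, 2.2 equiv, THF, −78 °C) is alkylated at C2 with F2 to give the chain-extended (Z)-vinyl iodide ketone F3.
   - Photo-oxygenation of the 2-silylfuran (O2, tetraphenylporphyrin, visible light, CH2Cl2, −78 °C) should give the γ-hydroxybutenolide F4, whose open form carries C6 as an aldehyde.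
   - An intramolecular Nozaki–Hiyama–Kishi coupling (CrCl2, NiCl2 cat., DMSO/THF, high dilution) joins C5 to C6 with retention of the Z geometry, and the C6 alkoxide relactonises to the 13-O-silyl ten-membered lactone F5. The (6S) isomer is expected for the same conformational reason as in step 19.
   - HF·pyridine then frees O13 and gives 30.

2. Step 17. The enol silane may decompose thermally, or the dienyl lactone may polymerise before the hindered C1–C6 bond forms. Fallback (stepwise anionic annulation in place of the cycloaddition), setting out from 24 and returning at 27: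
   - LiN(SiMe3)2 (THF, −78 °C, high dilution) forms the C2 lithium enolate of 24, which should add to C3 of the trienoate in a vinylogous Michael sense.
   - The resulting lithium furanolate closes the aldol onto C1 (Michael–aldol annulation). Cold protonation should give the tricyclic C1 carbinol with O10 triethylsilyl, O13 tert-butyldimethylsilyl and O8 triisopropylsilyl ethers F6.
   - HF·pyridine converts F6 into 27.

3. Step 23. Facial selectivity may be poor, with the peracid attacking the face of the C4=C5 alkene opposite to the one required. Fallback (delivery of the oxygen with the opposite facial sense through a halohydrin), setting out from 34 and returning at 35: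
   - NBS in aqueous DME at 0 °C forms the bromonium ion on the face the peracid prefers, and water opens it at the tertiary C4 from the other side to give the 4-hydroxy-5-bromo compound F7.
   - Ag2O in CH2Cl2 closes the epoxide with inversion at C5 under non-basic conditions and gives 35.

**Further compounds**

F1 | step 19 | (Z)-3-iodo-2-methylprop-2-en-1-ol | OC/C(C)=C\I
F2 | step 19 | (Z)-3-bromo-1-iodo-2-methylprop-1-ene | BrC/C(C)=C\I
F3 | step 19 | C2-alkylated furan ketone, (Z)-vinyl iodide (C1 ketone, C2–C5 chain, free O10–H) | CC(C)[Si](C(C)C)(C(C)C)O[C@H](c1coc([Si](C)(C)C(C)(C)C)c1CO[Si](C)(C)C(C)(C)C)C[C@@](C)(O)C(=O)CC/C(C)=C\I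
F4 | step 19 | γ-hydroxybutenolide from F3 (C6 lactol, mixture at C6) | CC(C)[Si](C(C)C)(C(C)C)O[C@H](C1=C(CO[Si](C)(C)C(C)(C)C)C(=O)OC1O)C[C@@](C)(O)C(=O)CC/C(C)=C\I
F5 | step 19 | (4Z,6S,8S,10R)-13-(tert-butyldimethylsilyloxy)-10-hydroxy-1-oxo-8-(triisopropylsilyloxy)germacra-4,7(11)-dien-12,6-olide | CC(C)[Si](C(C)C)(C(C)C)O[C@H]1C[C@@](C)(O)C(=O)CC/C(C)=C\[C@@H]2OC(=O)C(CO[Si](C)(C)C(C)(C)C)=C12
F6 | step 17 | tricyclic C1 carbinol with O10 triethylsilyl, O13 tert-butyldimethylsilyl and O8 triisopropylsilyl ethers | CC(C)[Si](C(C)C)(C(C)C)O[C@H]1C[C@@](C)(O[Si](CC)(CC)CC)[C@@]2(O)CCC(C)=C[C@]23OC(=O)C(CO[Si](C)(C)C(C)(C)C)=C13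
F7 | step 23 | 5-bromo-4-hydroxy compound from 34 (bromohydrin, OH on the face of the required epoxide) | C=C(C)C(=O)O[C@H]1C[C@@](C)(OC(C)=O)C(=O)CC[C@@](C)(O)[C@H](Br)[C@@H]2OC(=O)C(COC(C)=O)=C12
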